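## Retrosynthetic overview

1. Numbering: ring C1 (bears CH2OAc)=C2H–C3(=O)–C4 (quaternary oxirane carbon)–C5H (oxirane)–C6(=O); chain C1'H(OAc)–C2'H=C3'(CH3)–C4'H=C5'H–C6'HO. The plan rests on one feature of the single carbocycle: the C1=C2 alkene faces the C4–C5 oxirane across the ring, and C3 and C6 are carbonyl carbons with no configuration to preserve.
2. Last operations: the C3 and C6 ketones come from silyl-protected carbinols (desilylation, double Dess–Martin oxidation). The C3'–C6' dienal comes from a C2' aldehyde by two stabilised-ylide Wittig reactions, and C1'/C2' come from a dioxolane.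
3. Key disconnection: C1=C2 is opened by ring-closing metathesis. This leads to an open-chain cis-oxirane whose C4 arm is a vinyl carbinol (C3, C2) and whose C5 arm is a 2-(acetoxymethyl)allyl carbinol (C6, C1).
4. The diene goes back to one epoxy alcohol by oxidation and alkenylation at each terminus (a 2-lithioallyl ether at C6, vinylmagnesium bromide at C3).
5. Ring order: dioxolane first (from L-erythrulose, which supplies C1'). The oxirane follows, by Sharpless epoxidation of an E-trisubstituted allylic alcohol (sets C4 and C5). The cyclohexene is closed last, by metathesis.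

Key step: step 15

Assumption: the carbinol centres C3 and C6 are formed without reliable control and are erased in step 22. Names and SMILES show one epimer (both C–O bonds anti to the oxirane oxygen once the ring is closed), and the epimers are carried on together or separated for convenience.

## Route

Step 1
Reactants: 1 L-erythrulose [(3S)-1,3,4-trihydroxybutan-2-one]
Product: 2 3,4-O-isopropylidene-L-erythrulose [1-[(4S)-2,2-dimethyl-1,3-dioxolan-4-yl]-2-hydroxyethanone]
Conditions: Me2C(OMe)2, acetone, cat. p-TsOH·H2O, 0 °C → rt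
Reagents that add atoms: 2,2-dimethoxypropane, COC(C)(C)OC
Why: Acid-catalysed transketalisation should engage the vicinal 3,4-diol as the favoured five-membered dioxolane, leaving free the primary hydroxyl next to the ketone (future C3–O) and leaving the carbinol centre that becomes C1' untouched.

Step 2
Reactants: 2 3,4-O-isopropylidene-L-erythrulose
Product: 3 1-O-triethylsilyl-3,4-O-isopropylidene-L-erythrulose (carbonyl carbon = C4; CH2OSiEt3 = C3)
Conditions: Et3SiCl, imidazole, CH2Cl2, 0 °C
Reagents that add atoms: chlorotriethylsilane, CC[Si](Cl)(CC)CC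
Why: Imidazole-promoted silylation of the only free hydroxyl gives a primary triethylsilyl ether that can later be addressed selectively beside secondary TBS ethers.

Step 3
Reactants: 3 silyloxy ketone; 4 ethyl (triphenylphosphoranylidene)acetate
Product: 5 ethyl (E)-3-[(4R)-2,2-dimethyl-1,3-dioxolan-4-yl]-4-(triethylsilyloxy)but-2-enoate (ester cis to CH2OSiEt3)
Conditions: toluene, 80 °C
Reagents that add atoms: none
Why: Wittig olefination with a stabilised ylide, which α,α'-dialkoxy ketones accept without added base (so no enolisation at C1'), should place the ester trans to the branched dioxolanyl group and cis to the slimmer CH2OSiEt3 arm, which is the E geometry that later puts C3 and C6 on one side of the oxirane, and any Z isomer is removed by chromatography.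

Step 4
Reactants: 5 (E)-enoate
Product: 6 (E)-3-[(4R)-2,2-dimethyl-1,3-dioxolan-4-yl]-4-(triethylsilyloxy)but-2-en-1-ol
Conditions: i-Bu2AlH (2.5 equiv), CH2Cl2, −78 °C
Reagents that add atoms: none
Why: 1,2-Reduction of the enoate with i-Bu2AlH at low temperature gives the allylic alcohol (C6–OH) without touching the silyl ether, the acetonide or the alkene geometry.

Step 5
Reactants: 6 allylic alcohol
Product: 7 [(2R,3S)-3-[(4S)-2,2-dimethyl-1,3-dioxolan-4-yl]-3-(triethylsilyloxymethyl)oxiran-2-yl]methanol
Conditions: Ti(Oi-Pr)4 (20 mol %), D-(−)-diethyl tartrate (24 mol %), t-BuOOH (decane), 4 Å MS, CH2Cl2, −20 °C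
Reagents that add atoms: tert-butyl hydroperoxide, CC(C)(C)OO
Why: In the Sharpless asymmetric epoxidation the C6 hydroxyl anchors the alkene to the titanium–tartrate complex and the D-(−)-tartrate delivers oxygen to one face, setting C5 (R in 7) and C4 (S in 7) together; reagent control is expected to override the weak bias of the C1' dioxolane, and the E geometry becomes the cis relation of the C3 and C6 arms.

Step 6
Reactants: 7 epoxy alcohol
Product: 8 (2S,3R)-3-[(4S)-2,2-dimethyl-1,3-dioxolan-4-yl]-3-(triethylsilyloxymethyl)oxirane-2-carbaldehyde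
Conditions: Dess–Martin periodinane, pyridine, CH2Cl2, 0 °C → rt
Reagents that add atoms: none
Why: Buffered Dess–Martin oxidation turns the primary alcohol into the C6 aldehyde under neutral conditions that spare the oxirane and the triethylsilyl ether, and the oxirane C5–H is not prone to enolisation.

Step 7
Reactants: 9 2-bromoprop-2-en-1-ol
Product: 10 2-bromo-3-(4-methoxybenzyloxy)prop-1-ene
Conditions: NaH, 4-MeOC6H4CH2Cl, cat. n-Bu4NI, THF, 0 °C → rt
Reagents that add atoms: 4-methoxybenzyl chloride, COc1ccc(CCl)cc1
Why: Williamson etherification masks the hydroxyl as a PMB ether that tolerates halogen–lithium exchange, cannot migrate to the carbanion as a silyl group might, and is later removed oxidatively beside silyl ethers.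

Step 8
Reactants: 10 2-bromo-3-(4-methoxybenzyloxy)prop-1-ene; 8 epoxy aldehyde
Product: 12 open-chain C6 carbinol [C5 of the oxirane now carries CH(OH)C(=CH2)CH2OPMB; C3 still CH2OSiEt3], via alkenyllithium 11 (not isolated)
Conditions: 10 (1.5 equiv), t-BuLi (3.0 equiv), Et2O, −78 °C; then 8, −78 °C; aqueous quench at −78 °C
Reagents that add atoms: none
Why: Bromine–lithium exchange with two equivalents of t-BuLi per bromide gives the 2-lithioallyl ether, stable at −78 °C, which adds 1,2 to the aldehyde faster than it attacks the oxirane, and the new C6 centre is under Felkin–Anh bias only, which suffices because it becomes a ketone in step 22.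

Step 9
Reactants: 12 C6 carbinol
Product: 13 C6 tert-butyldimethylsilyl ether of 12
Conditions: TBSOTf, 2,6-lutidine, CH2Cl2, −78 → −20 °C
Reagents that add atoms: tert-butyldimethylsilyl triflate, CC(C)(C)[Si](C)(C)OS(=O)(=O)C(F)(F)F
Why: Silyl triflate/lutidine silylation protects the hindered secondary allylic alcohol at low temperature without disturbing the oxirane, the acetonide or the primary triethylsilyl ether.

Step 10
Reactants: 13 C6 silyl ether
Product: 15 C3 aldehyde (formyl group on the quaternary oxirane carbon C4), via alkoxysulfonium chloride 14 (not isolated)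
Conditions: (COCl)2, DMSO, CH2Cl2, −78 → −35 °C; then Et3N, −78 → 0 °C
Reagents that add atoms: none
Why: This is a Swern oxidation applied directly to the silyl ether: chlorodimethylsulfonium chloride exchanges with primary triethylsilyl ethers while secondary TBS ethers stay inert, and the alkoxysulfonium salt collapses with Et3N to an aldehyde that has no α-hydrogen at C4 and so cannot epimerise.

Step 11
Reactants: 15 C3 aldehyde; 16 vinylmagnesium bromide
Product: 17 C3 vinyl carbinol [C4 now carries CH(OH)CH=CH2]
Conditions: THF, −78 °C; aqueous quench at −78 °C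
Reagents that add atoms: none
Why: Grignard 1,2-addition to the activated α-oxygenated aldehyde installs C2 and its terminal methylene, and the C3 centre forms without reliable control, which is acceptable because step 22 oxidises it.

Step 12
Reactants: 17 C3 vinyl carbinol
Product: 18 C3,C6-bis(tert-butyldimethylsilyl) ether with the PMB ether retained
Conditions: TBSOTf, 2,6-lutidine, CH2Cl2, −40 → 0 °C
Reagents that add atoms: tert-butyldimethylsilyl triflate, CC(C)(C)[Si](C)(C)OS(=O)(=O)C(F)(F)F
Why: The reactive silyl triflate is needed to silylate the carbinol next to the quaternary C4, and lutidine buffering keeps the oxirane, acetonide and PMB ether intact.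

Step 13
Reactants: 18 bis-silyl PMB ether
Product: 19 primary allylic alcohol [C6 arm ends in C(=CH2)CH2OH]
Conditions: DDQ, CH2Cl2/aq pH 7 phosphate buffer, 0 °C
Reagents that add atoms: none
Why: Oxidative PMB cleavage (hydride abstraction at the electron-rich benzylic position, then hydrolysis) frees only the primary allylic alcohol and leaves the silyl ethers, acetonide, oxirane and both unactivated alkenes alone.

Step 14
Reactants: 19 primary allylic alcohol
Product: 20 acyclic cis-epoxide diene (metathesis precursor): C4 carries CH(OTBS)CH=CH2 and the dioxolane; C5 carries CH(OTBS)C(=CH2)CH2OAc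
Conditions: Ac2O, pyridine, cat. DMAP, CH2Cl2, 0 °C → rt
Reagents that add atoms: acetic anhydride, CC(=O)OC(C)=O
Why: DMAP-catalysed acetylation installs the CH2OAc group of the target at the point where no organometallic step remains.

Step 15
Reactants: 20 acyclic cis-epoxide diene
Product: 21 epoxycyclohexene (7-oxabicyclo[4.1.0]hept-3-ene core): CH2OAc on C1; OTBS on C3 and C6; dioxolane on C4
Conditions: second-generation Hoveyda–Grubbs catalyst RuCl2(H2IMes)(=CH-C6H4-2-Oi-Pr) (10 mol %, two portions), 1,4-benzoquinone (20 mol %), degassed toluene (2 mM), 80 °C, Ar sparge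
Reagents that add atoms: none
Why: The ruthenium alkylidene should load first on the monosubstituted vinyl group at C2, then add [2+2] to the 1,1-disubstituted alkene on the C6 arm and cyclorevert, which forms C1=C2 and returns Ru=CH2 while ethylene is swept out. The closest known reaction type is ring-closing metathesis of oxygenated octa-1,7-dienes to trisubstituted cyclohexenes, as used for carbasugar-type rings bearing a CH2OR group on the alkene. The six-membered carbocycle is closed by joining the two alkene termini C2 and C1, and the ring size allows only the endocyclic cis alkene. No stereocentre is created, and C3, C4, C5, C6 and C1' are spectators. The step needs cyclisation to beat oligomerisation and needs no other π-system to take part: the cis-oxirane fixes both arms on one side with a near-eclipsed C3–C4–C5–C6 unit, high dilution helps, and the dienal is not yet present. Either epimer at C3 or C6 can reach the closing geometry, so the mixture should converge on the same ring skeleton.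

Step 16
Reactants: 21 epoxycyclohexene acetonide
Product: 22 C1',C2'-diol
Conditions: AcOH/THF/H2O (4:1:1), 45 °C
Reagents that add atoms: none
Why: Mild aqueous-acid ketal hydrolysis should cleave the terminal dioxolane faster than the hindered secondary TBS ethers, and the oxirane, flanked by electron-withdrawing C–O bonds on all sides, should resist acid-promoted opening.

Step 17
Reactants: 22 diol
Product: 24 C1' acetate with C2' triethylsilyl ether, via primary triethylsilyl ether 23 (not isolated)
Conditions: Et3SiCl (1.05 equiv), pyridine, CH2Cl2, −20 °C; then Ac2O, cat. DMAP, 0 °C → rt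
Reagents that add atoms: chlorotriethylsilane, CC[Si](Cl)(CC)CC; acetic anhydride, CC(=O)OC(C)=O
Why: Steric differentiation lets Et3SiCl silylate only the primary C2' hydroxyl at low temperature, and DMAP-catalysed acetylation in the same flask esterifies the C1' hydroxyl with retention because the C1'–O bond is never broken.

Step 18
Reactants: 24 acetate silyl ether
Product: 25 C2' primary alcohol (C1' acetate; ring TBS ethers retained)
Conditions: HF·pyridine, pyridine, THF, 0 °C
Reagents that add atoms: none
Why: Buffered HF·pyridine removes a primary triethylsilyl ether far faster than hindered secondary TBS ethers, and the weakly acidic medium disfavours acetyl migration from O–C1' to O–C2'.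

Step 19
Reactants: 25 primary alcohol; 26 2-(triphenylphosphoranylidene)propanal
Product: 28 (E)-enal [C1'H(OAc)–C2'H=C3'(CH3)–C4'HO], via acetoxy aldehyde 27 (not isolated)
Conditions: Dess–Martin periodinane, pyridine, CH2Cl2, 0 °C → rt; then 26 (3 equiv), rt → 40 °C
Reagents that add atoms: none
Why: Dess–Martin oxidation followed by Wittig olefination in the same flask avoids isolating the α-acetoxy aldehyde (which could epimerise at C1' or eliminate with oxirane opening), and the stabilised α-methyl formyl ylide should give the E trisubstituted C2'=C3' alkene.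

Step 20
Reactants: 28 (E)-enal; 29 (triphenylphosphoranylidene)acetaldehyde
Product: 30 (E,E)-dienal with both ring TBS ethers
Conditions: 29 (1.3 equiv), toluene, 70 °C
Reagents that add atoms: none
Why: A second Wittig homologation with the stabilised formylmethylene ylide adds C5' and C6' with E geometry at C4'=C5' under base-free conditions that spare both acetates, and a small excess of ylide with moderate heating limits further homologation.

Step 21
Reactants: 30 bis-silyl dienal
Product: 31 C3,C6-diol
Conditions: 48% aq HF, MeCN, 0 °C → rt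
Reagents that add atoms: none
Why: Acidic fluoride cleavage removes both secondary TBS ethers without base, so Payne rearrangement, acetate migration and condensation of the dienal should be avoided.

Step 22
Reactants: 31 diol
Product: 32 target CNP0307549.1
Conditions: Dess–Martin periodinane (4 equiv), CH2Cl2, 0 °C → rt
Reagents that add atoms: none
Why: Double Dess–Martin oxidation converts both carbinols into ketones under neutral conditions, so every C3/C6 epimer converges on the single ene-dione while C4, C5 and C1' are not touched.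

## Compound list

1 | L-erythrulose, (3S)-1,3,4-trihydroxybutan-2-one | OCC(=O)[C@@H](O)CO | starting material
2 | 3,4-O-isopropylidene-L-erythrulose | OCC(=O)[C@@H]1COC(C)(C)O1 | intermediate
3 | 1-O-triethylsilyl-3,4-O-isopropylidene-L-erythrulose | CC[Si](CC)(CC)OCC(=O)[C@@H]1COC(C)(C)O1 | intermediate
4 | ethyl (triphenylphosphoranylidene)acetate | CCOC(=O)C=P(c1ccccc1)(c1ccccc1)c1ccccc1 | starting material
5 | ethyl (E)-3-[(4R)-2,2-dimethyl-1,3-dioxolan-4-yl]-4-(triethylsilyloxy)but-2-enoate | CCOC(=O)/C=C(\CO[Si](CC)(CC)CC)[C@@H]1COC(C)(C)O1 | intermediate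
6 | (E)-3-[(4R)-2,2-dimethyl-1,3-dioxolan-4-yl]-4-(triethylsilyloxy)but-2-en-1-ol | OC/C=C(\CO[Si](CC)(CC)CC)[C@@H]1COC(C)(C)O1 | intermediate
7 | [(2R,3S)-3-[(4S)-2,2-dimethyl-1,3-dioxolan-4-yl]-3-(triethylsilyloxymethyl)oxiran-2-yl]methanol | CC[Si](CC)(CC)OC[C@]1([C@@H]2COC(C)(C)O2)O[C@@H]1CO | intermediate
8 | (2S,3R)-3-[(4S)-2,2-dimethyl-1,3-dioxolan-4-yl]-3-(triethylsilyloxymethyl)oxirane-2-carbaldehyde | CC[Si](CC)(CC)OC[C@]1([C@@H]2COC(C)(C)O2)O[C@@H]1C=O | intermediate
9 | 2-bromoprop-2-en-1-ol (2-bromoallyl alcohol) | OCC(Br)=C | starting material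
10 | 2-bromo-3-(4-methoxybenzyloxy)prop-1-ene | C=C(Br)COCc1ccc(OC)cc1 | intermediate
11 | 3-(4-methoxybenzyloxy)prop-1-en-2-yllithium | [Li]C(=C)COCc1ccc(OC)cc1 | intermediate
12 | C6 carbinol: oxirane of 7 with CH(OH)C(=CH2)CH2OPMB on C5 | CC[Si](CC)(CC)OC[C@]1([C@@H]2COC(C)(C)O2)O[C@@H]1[C@@H](O)C(=C)COCc1ccc(OC)cc1 | intermediate
13 | C6 TBS ether of 12 | CC[Si](CC)(CC)OC[C@]1([C@@H]2COC(C)(C)O2)O[C@@H]1[C@@H](O[Si](C)(C)C(C)(C)C)C(=C)COCc1ccc(OC)cc1 | intermediate
14 | C3 alkoxydimethylsulfonium chloride | C[S+](C)OC[C@]1([C@@H]2COC(C)(C)O2)O[C@@H]1[C@@H](O[Si](C)(C)C(C)(C)C)C(=C)COCc1ccc(OC)cc1.[Cl-] | intermediate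
15 | C3 aldehyde on the quaternary oxirane carbon | O=C[C@]1([C@@H]2COC(C)(C)O2)O[C@@H]1[C@@H](O[Si](C)(C)C(C)(C)C)C(=C)COCc1ccc(OC)cc1 | intermediate
16 | vinylmagnesium bromide | C=C[Mg]Br | starting material
17 | C3 vinyl carbinol | C=C[C@@H](O)[C@]1([C@@H]2COC(C)(C)O2)O[C@@H]1[C@@H](O[Si](C)(C)C(C)(C)C)C(=C)COCc1ccc(OC)cc1 | intermediate
18 | C3,C6-bis-TBS ether, PMB ether | C=C[C@@H](O[Si](C)(C)C(C)(C)C)[C@]1([C@@H]2COC(C)(C)O2)O[C@@H]1[C@@H](O[Si](C)(C)C(C)(C)C)C(=C)COCc1ccc(OC)cc1 | intermediate
19 | C3,C6-bis-TBS ether, primary allylic alcohol | C=C[C@@H](O[Si](C)(C)C(C)(C)C)[C@]1([C@@H]2COC(C)(C)O2)O[C@@H]1[C@@H](O[Si](C)(C)C(C)(C)C)C(=C)CO | intermediate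
20 | acyclic cis-epoxide diene acetate (metathesis precursor) | C=C[C@@H](O[Si](C)(C)C(C)(C)C)[C@]1([C@@H]2COC(C)(C)O2)O[C@@H]1[C@@H](O[Si](C)(C)C(C)(C)C)C(=C)COC(C)=O | intermediate
21 | epoxycyclohexene with C3 and C6 TBS ethers and C1'/C2' acetonide | CC(=O)OCC1=C[C@@H](O[Si](C)(C)C(C)(C)C)[C@]2([C@@H]3COC(C)(C)O3)O[C@@H]2[C@H]1O[Si](C)(C)C(C)(C)C | intermediate
22 | C1',C2'-diol | CC(=O)OCC1=C[C@@H](O[Si](C)(C)C(C)(C)C)[C@]2([C@@H](O)CO)O[C@@H]2[C@H]1O[Si](C)(C)C(C)(C)C | intermediate
23 | C2' triethylsilyl ether, C1' alcohol | CC(=O)OCC1=C[C@@H](O[Si](C)(C)C(C)(C)C)[C@]2([C@@H](O)CO[Si](CC)(CC)CC)O[C@@H]2[C@H]1O[Si](C)(C)C(C)(C)C | intermediate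
24 | C1' acetate, C2' triethylsilyl ether | CC(=O)OCC1=C[C@@H](O[Si](C)(C)C(C)(C)C)[C@]2([C@@H](OC(C)=O)CO[Si](CC)(CC)CC)O[C@@H]2[C@H]1O[Si](C)(C)C(C)(C)C | intermediate
25 | C1' acetate, C2' primary alcohol | CC(=O)OCC1=C[C@@H](O[Si](C)(C)C(C)(C)C)[C@]2([C@@H](OC(C)=O)CO)O[C@@H]2[C@H]1O[Si](C)(C)C(C)(C)C | intermediate
26 | 2-(triphenylphosphoranylidene)propanal | CC(C=O)=P(c1ccccc1)(c1ccccc1)c1ccccc1 | starting material
27 | C1' acetate, C2' aldehyde | CC(=O)OCC1=C[C@@H](O[Si](C)(C)C(C)(C)C)[C@]2([C@@H](OC(C)=O)C=O)O[C@@H]2[C@H]1O[Si](C)(C)C(C)(C)C | intermediate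
28 | (E)-2-methyl enal (C4' aldehyde) | CC(=O)OCC1=C[C@@H](O[Si](C)(C)C(C)(C)C)[C@]2([C@H](/C=C(C)/C=O)OC(C)=O)O[C@@H]2[C@H]1O[Si](C)(C)C(C)(C)C | intermediate
29 | (triphenylphosphoranylidene)acetaldehyde | O=CC=P(c1ccccc1)(c1ccccc1)c1ccccc1 | starting material
30 | (E,E)-dienal, C3,C6-bis-TBS ether | CC(=O)OCC1=C[C@@H](O[Si](C)(C)C(C)(C)C)[C@]2([C@H](/C=C(C)/C=C/C=O)OC(C)=O)O[C@@H]2[C@H]1O[Si](C)(C)C(C)(C)C | intermediate
31 | (E,E)-dienal, C3,C6-diol | CC(=O)OCC1=C[C@@H](O)[C@]2([C@H](/C=C(C)/C=C/C=O)OC(C)=O)O[C@@H]2[C@H]1O | intermediate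
32 | CNP0307549.1 (C4 R, C5 S, C1' S) | CC(=O)OCC1=CC(=O)[C@]2([C@H](/C=C(C)/C=C/C=O)OC(C)=O)O[C@@H]2C1=O | target

## Step count and main risks

Total step count: 22. Longest linear sequence: 21 (steps 1–6 and 8–22; step 7 is a one-step branch).

**Step 15 (ring-closing metathesis).** Initiation at the C2 vinyl group may be too slow, because the C3 silyl ether and the quaternary C4 shield it. Catalyst decay, double-bond migration or intermolecular coupling could then overtake ring closure.
- The fallback is a relay metathesis that sets out from aldehyde 15 and comes back at 21.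
- Allyl propargyl ether is hydrozirconated at the alkyne with Cp2Zr(H)Cl, transmetalated with Me2Zn and added to 15 to give the relay carbinol F1.
- TBSOTf/2,6-lutidine gives the relay bis-silyl ether F2, DDQ gives the relay primary alcohol F3, and Ac2O/DMAP gives the relay acetate F4.
- With the same ruthenium catalyst the unhindered allyl ether terminus is engaged first and a five-membered ring closure expels 2,5-dihydrofuran.
- The alkylidene is thereby placed directly on C2, from where closure onto the 1,1-disubstituted alkene gives 21.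

**Step 3 (Wittig olefination).** The E/Z selectivity may be poor or reversed, since both ketone substituents carry α-oxygen and differ only in branching.
- The fallback enforces the geometry with a ring. It sets out from 2 and comes back at 6.
- The α-hydroxy ketone 2 is heated with (triphenylphosphoranylidene)ketene (Bestmann ylide). O-acylation and intramolecular Wittig reaction give the butenolide F5, in which C3 and C6 are necessarily cis.
- Excess i-Bu2AlH gives the cis-related diol F6.
- Pivaloyl chloride (1 equiv, pyridine, −20 °C) acylates the less hindered C6 hydroxyl to give the monopivalate F7.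
- Et3SiCl/imidazole gives the silyl pivalate F8, and i-Bu2AlH removes the pivalate to give 6.

**Step 20 (second Wittig homologation).** The hindered α-methyl enal may react slowly, while the less hindered product dienal reacts again with the ylide, so material could be lost to repeated homologation.
- The fallback replaces olefination by cross-metathesis. It sets out from 28 and comes back at 30.
- Non-basic methylenation of the aldehyde (Zn, CH2I2, Ti(Oi-Pr)4, THF) gives the terminal diene F9.
- Cross-metathesis of its monosubstituted terminus with excess acrolein follows, using the second-generation Hoveyda–Grubbs catalyst RuCl2(H2IMes)(=CH-C6H4-2-Oi-Pr) in CH2Cl2 at 40 °C.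
- This should give the E C4'=C5' enal 30, because the trisubstituted C2'=C3' and C1=C2 alkenes are too hindered to take part.

## Further compounds

F1 | step 15 | relay carbinol, C3 bears (E)-CH=CHCH2OCH2CH=CH2 | C=CCOC/C=C/[C@@H](O)[C@]1([C@@H]2COC(C)(C)O2)O[C@@H]1[C@@H](O[Si](C)(C)C(C)(C)C)C(=C)COCc1ccc(OC)cc1
F2 | step 15 | relay bis-silyl ether | C=CCOC/C=C/[C@@H](O[Si](C)(C)C(C)(C)C)[C@]1([C@@H]2COC(C)(C)O2)O[C@@H]1[C@@H](O[Si](C)(C)C(C)(C)C)C(=C)COCc1ccc(OC)cc1
F3 | step 15 | relay primary alcohol | C=CCOC/C=C/[C@@H](O[Si](C)(C)C(C)(C)C)[C@]1([C@@H]2COC(C)(C)O2)O[C@@H]1[C@@H](O[Si](C)(C)C(C)(C)C)C(=C)CO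
F4 | step 15 | relay acetate | C=CCOC/C=C/[C@@H](O[Si](C)(C)C(C)(C)C)[C@]1([C@@H]2COC(C)(C)O2)O[C@@H]1[C@@H](O[Si](C)(C)C(C)(C)C)C(=C)COC(C)=O
F5 | step 3 | butenolide, 4-(2,2-dimethyl-1,3-dioxolan-4-yl)furan-2(5H)-one | O=C1OCC(=C1)[C@@H]2COC(C)(C)O2
F6 | step 3 | cis-related diol, (E)-2-(2,2-dimethyl-1,3-dioxolan-4-yl)but-2-ene-1,4-diol | OC/C=C(\CO)[C@@H]1COC(C)(C)O1
F7 | step 3 | monopivalate at C6–O | CC(C)(C)C(=O)OC/C=C(\CO)[C@@H]1COC(C)(C)O1
F8 | step 3 | silyl pivalate, C3–OSiEt3 and C6–OPiv | CC(C)(C)C(=O)OC/C=C(\CO[Si](CC)(CC)CC)[C@@H]1COC(C)(C)O1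
F9 | step 20 | terminal diene, C4'H=CH2 | CC(=O)OCC1=C[C@@H](O[Si](C)(C)C(C)(C)C)[C@]2([C@H](/C=C(C)/C=C)OC(C)=O)O[C@@H]2[C@H]1O[Si](C)(C)C(C)(C)C
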